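**Assumptions (one line each)**
- Compound 1, but-2-yn-1-ol, ethynyltrimethylsilane, methyl propiolate and angelic acid are taken as commercial; common reagents are not numbered.
- Germacrane numbering (C1–C15) is used in the explanations; the target is (6R,7R,8S,10R), 4Z, with a (Z)-angelate.
- The sense of ligand induction in the new step (17) is assumed by analogy; the (S,S) ligand is written and its enantiomer is used if it proves mismatched.

**Retrosynthetic overview**
1. The angelate is put on the free C8–OH last.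
2. The 10-membered carbocycle and the α-methylene-γ-lactone are formed together by closing C6–C7 with a new Cr-catalysed, ligand-controlled macrocyclising 2-(alkoxycarbonyl)allylation–lactonisation of a Z-enal / 2-(bromomethyl)enoate; this sets C6 and C7.
3. The bromo-enoate comes from a C7 aldehyde by vinylalumination with methyl propiolate and SN2′ bromination.
4. The 3(2H)-furanone is made first, by Au(I) 5-endo-dig cyclisation of an α′-hydroxy ynone assembled from a Weinreb amide (C7–C10; C8 from the chiral pool, C10 by enolate methylation/hydroxylation) and a Z-enyne (C2–C6; Red-Al/I2 then Sonogashira).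
5. Ring order: furanone, then carbocycle and lactone in one step.

**Route**

Step 1
Reactants: 1, (5S)-5-[(trityloxy)methyl]dihydrofuran-2(3H)-one
Product: 2, (3R,5S)-3-methyl-5-[(trityloxy)methyl]dihydrofuran-2(3H)-one
Conditions: LDA, THF, −78 °C; MeI, −78 → −40 °C
Reagents that add atoms: iodomethane, CI
Why: Lithium enolate alkylation, with MeI entering anti to the bulky CH2OTr group; this centre is re-enolised in step 2, so both epimers are usable.

Step 2
Reactants: 2
Product: 3, (3R,5S)-3-hydroxy-3-methyl-5-[(trityloxy)methyl]dihydrofuran-2(3H)-one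
Conditions: KHMDS, THF, −78 °C; then trans-2-(phenylsulfonyl)-3-phenyloxaziridine, −78 °C
Reagents that add atoms: Davis oxaziridine, O=S(=O)(c1ccccc1)N1OC1c1ccccc1 (adds O)
Why: Davis enolate hydroxylation; the oxidant attacks the tetrasubstituted enolate on the face opposite CH2OTr, giving the tertiary alcohol trans to it (3R), which is C10 (R) of the target.

Step 3
Reactants: 3
Product: 4, (2R,4S)-2,4-dihydroxy-N-methoxy-N,2-dimethyl-5-(trityloxy)pentanamide
Conditions: MeNHOMe·HCl, Me3Al, CH2Cl2, 0 °C → rt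
Reagents that add atoms: N,O-dimethylhydroxylamine hydrochloride, CNOC.Cl
Why: Weinreb aminolysis of the γ-lactone by the aluminium amide; no stereocentre is touched.

Step 4
Reactants: 4
Product: 5, (2R,4S)-4-[(tert-butyldimethylsilyl)oxy]-2-hydroxy-N-methoxy-N,2-dimethyl-5-(trityloxy)pentanamide
Conditions: TBSOTf (1.15 equiv), 2,6-lutidine, CH2Cl2, −78 °C
Reagents that add atoms: TBSOTf, CC(C)(C)[Si](C)(C)OS(=O)(=O)C(F)(F)F
Why: Selective silylation of the secondary OH over the hindered tertiary α-hydroxy amide OH; it also blocks relactonisation.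

Step 5
Reactants: 6, but-2-yn-1-ol
Product: 7, (2Z)-3-iodobut-2-en-1-ol
Conditions: Red-Al, Et2O, 0 °C → rt; then I2, THF, −78 → 0 °C
Reagents that add atoms: iodine, II
Why: Hydroxyl-directed trans-hydroalumination and iodinolysis with retention places I cis to CH2OH, which fixes the 4Z alkene geometry.

Step 6
Reactants: 7
Product: 8, 1-({[(2Z)-3-iodobut-2-en-1-yl]oxy}methyl)-4-methoxybenzene
Conditions: NaH, PMBCl, Bu4NI (cat.), THF/DMF, 0 °C → rt
Reagents that add atoms: 4-methoxybenzyl chloride, COc1ccc(CCl)cc1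
Why: Williamson etherification; PMB is later removed oxidatively in the presence of silyl ethers and an allylic bromide.

Step 7
Reactants: 8; 9, ethynyltrimethylsilane
Product: 10, {(3Z)-5-[(4-methoxybenzyl)oxy]-3-methylpent-3-en-1-yn-1-yl}trimethylsilane
Conditions: PdCl2(PPh3)2 (2 mol %), CuI (4 mol %), Et3N, THF, rt
Reagents that add atoms: none
Why: Sonogashira coupling of a vinyl iodide proceeds with retention of alkene geometry.

Step 8
Reactants: 10
Product: 11, 1-methoxy-4-({[(2Z)-3-methylpent-2-en-4-yn-1-yl]oxy}methyl)benzene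
Conditions: K2CO3, MeOH, rt
Reagents that add atoms: none
Why: Protiodesilylation of the alkynylsilane.

Step 9
Reactants: 5; 11 (2.3 equiv)
Product: 12, (2Z,7R,9S)-9-[(tert-butyldimethylsilyl)oxy]-7-hydroxy-1-[(4-methoxybenzyl)oxy]-3,7-dimethyl-10-(trityloxy)dec-2-en-4-yn-6-one
Conditions: 11, n-BuLi (2.2 equiv), THF, −78 °C; then 5, −78 → −20 °C; aq NH4Cl
Reagents that add atoms: none
Why: Acetylide acylation by a Weinreb amide (the chelated tetrahedral intermediate stops at the ynone); the first equivalent of acetylide deprotonates the tertiary OH.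

Step 10
Reactants: 12
Product: 13, (2R)-2-{(2S)-2-[(tert-butyldimethylsilyl)oxy]-3-(trityloxy)propyl}-5-{(2Z)-4-[(4-methoxybenzyl)oxy]but-2-en-2-yl}-2-methylfuran-3(2H)-one
Conditions: (Ph3P)AuNTf2 (3 mol %), toluene, rt
Reagents that add atoms: none
Why: Au(I)-catalysed 5-endo-dig hydroalkoxylation of the α′-hydroxy ynone gives the 3(2H)-furanone; no bond to C10 is broken, so its configuration is retained.

Step 11
Reactants: 13
Product: 14, (2R)-2-{(2S)-2-[(tert-butyldimethylsilyl)oxy]-3-hydroxypropyl}-5-{(2Z)-4-[(4-methoxybenzyl)oxy]but-2-en-2-yl}-2-methylfuran-3(2H)-one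
Conditions: HCO2H/Et2O (1:1), 0 °C → rt, 30 min
Reagents that add atoms: none
Why: Mild acidolysis of the trityl ether (via the stabilised trityl cation) leaves the secondary TBS ether, the PMB ether and the vinylogous ester intact.

Step 12
Reactants: 14
Product: 15, (2S)-2-[(tert-butyldimethylsilyl)oxy]-3-[(2R)-5-{(2Z)-4-[(4-methoxybenzyl)oxy]but-2-en-2-yl}-2-methyl-3-oxo-2,3-dihydrofuran-2-yl]propanal
Conditions: Dess–Martin periodinane, NaHCO3, CH2Cl2, 0 °C
Reagents that add atoms: none
Why: Buffered Dess–Martin oxidation gives the α-silyloxy aldehyde without epimerising C8.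

Step 13
Reactants: 15; 16, methyl propiolate
Product: 17, methyl 2-{(1RS,2S)-2-[(tert-butyldimethylsilyl)oxy]-1-hydroxy-3-[(2R)-5-{(2Z)-4-[(4-methoxybenzyl)oxy]but-2-en-2-yl}-2-methyl-3-oxo-2,3-dihydrofuran-2-yl]propyl}prop-2-enoate
Conditions: 16, DIBAL-H, NMO, THF, 0 °C (forms the vinylalane); then 15, 0 °C → rt
Reagents that add atoms: none (16 is the reactant; DIBAL-H adds only H)
Why: Vinylalumination, an amine-free Morita–Baylis–Hillman equivalent: the [α-(methoxycarbonyl)vinyl]alane adds 1,2 to the aldehyde and forms C7–C11; the C7 carbinol mixture is irrelevant because C7 becomes sp2 in step 14.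

Step 14
Reactants: 17
Product: 18, methyl (2Z,4S)-2-(bromomethyl)-4-[(tert-butyldimethylsilyl)oxy]-5-[(2R)-5-{(2Z)-4-[(4-methoxybenzyl)oxy]but-2-en-2-yl}-2-methyl-3-oxo-2,3-dihydrofuran-2-yl]pent-2-enoate
Conditions: NBS, Me2S, CH2Cl2, 0 °C → rt
Reagents that add atoms: N-bromosuccinimide, O=C1CCC(=O)N1Br (adds Br)
Why: SN2′ bromination of the Baylis–Hillman-type alcohol via its alkoxysulfonium salt gives the thermodynamically preferred (Z)-2-(bromomethyl)enoate.

Step 15
Reactants: 18
Product: 19, methyl (2Z,4S)-2-(bromomethyl)-4-[(tert-butyldimethylsilyl)oxy]-5-{(2R)-5-[(2Z)-4-hydroxybut-2-en-2-yl]-2-methyl-3-oxo-2,3-dihydrofuran-2-yl}pent-2-enoate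
Conditions: DDQ, CH2Cl2/pH 7 buffer, 0 °C
Reagents that add atoms: none
Why: Oxidative PMB cleavage under neutral conditions tolerates the allylic bromide, the TBS ether and the dienone.

Step 16
Reactants: 19
Product: 20, methyl (2Z,4S)-2-(bromomethyl)-4-[(tert-butyldimethylsilyl)oxy]-5-{(2R)-2-methyl-3-oxo-5-[(2Z)-4-oxobut-2-en-2-yl]-2,3-dihydrofuran-2-yl}pent-2-enoate
Conditions: Dess–Martin periodinane, NaHCO3, CH2Cl2, 0 °C, dark; used crude
Reagents that add atoms: none
Why: Dess–Martin oxidation of the allylic alcohol under buffered, nucleophile-free conditions gives the Z-enal without Z/E isomerisation.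

Step 17
Reactants: 20
Product: 21, (2Z,4R,8S,9S,11R)-9-[(tert-butyldimethylsilyl)oxy]-2,11-dimethyl-7-methylidene-5,14-dioxatricyclo[9.2.1.0^4,8]tetradeca-1(13),2-diene-6,12-dione (8-O-TBS-8-desangeloyl-lychnopholide; germacrane 6R,7S,8S,10R)
Conditions: CrCl2 (20 mol %), (S,S)-tBu-carbazole-bis(oxazoline) ligand L* (22 mol %), Mn powder (4 equiv), Cp2ZrCl2 (1.5 equiv), LiCl, THF/MeCN, rt, syringe-pump addition of 20 over 12 h (final 2 mM); then PPTS, CH2Cl2, rt
Reagents that add atoms: none (Br and MeOH are lost)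
Why: Proposed new method: a Cr-catalytic, chiral-ligand-controlled intramolecular 2-(alkoxycarbonyl)allylation–lactonisation (a macrocyclising Nozaki–Hiyama–Kishi/Barbier allylation), in which Mn(0) regenerates Cr(II)·L*, two Cr(II) turn the allylic bromide into a configurationally labile allyl–Cr(III)·L* that is aldehyde-selective (it ignores the C1 vinylogous-ester ketone, where allylzinc could close a five-membered carbinol) and adds through C7 to the tethered Z-enal via a six-membered chair transition state, with C–C formation anti to the C8 OTBS group and C8–H eclipsing the allyl unit (7S), the ring tether plus L* selecting the aldehyde face for the trans C6–C7 relationship (6R), Cp2ZrCl2 cleaving Cr–O for turnover, and the γ-hydroxy ester then lactonising; the closest known reaction types are stoichiometric CrCl2 or Zn Barbier closures of 10-membered sesquiterpene-lactone rings and intermolecular Cr-catalysed asymmetric 2-(alkoxycarbonyl)allylation of aldehydes, neither shown as a catalytic, ligand-controlled medium-ring closure with a γ-oxygenated allyl donor.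

Step 18
Reactants: 21
Product: 22, (2Z,4R,8R,9S,11R)-9-hydroxy-2,11-dimethyl-7-methylidene-5,14-dioxatricyclo[9.2.1.0^4,8]tetradeca-1(13),2-diene-6,12-dione (8-desangeloyl-lychnopholide)
Conditions: HF·pyridine, pyridine/THF, 0 °C → rt
Reagents that add atoms: none
Why: Buffered HF desilylation removes the secondary TBS ether without attacking the α-methylene lactone or the furanone.

Step 19
Reactants: 22; 23, angelic acid [(2Z)-2-methylbut-2-enoic acid]
Product: 24, lychnopholide, (2Z,4R,8R,9S,11R)-2,11-dimethyl-7-methylidene-6,12-dioxo-5,14-dioxatricyclo[9.2.1.0^4,8]tetradeca-1(13),2-dien-9-yl (2Z)-2-methylbut-2-enoate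
Conditions: 23, 2,4,6-trichlorobenzoyl chloride, Et3N, toluene, rt, 2 h; then 22, 75 °C (no DMAP)
Reagents that add atoms: none (23 is the reactant)
Why: Yamaguchi-type mixed-anhydride esterification without a nucleophilic catalyst acylates the hindered C8–OH while preserving the (Z)-angelate geometry; C8 keeps its configuration.

**Compound list**

1 | (5S)-5-[(trityloxy)methyl]dihydrofuran-2(3H)-one | O=C1CC[C@@H](COC(c2ccccc2)(c2ccccc2)c2ccccc2)O1 | starting material
2 | (3R,5S)-3-methyl-5-[(trityloxy)methyl]dihydrofuran-2(3H)-one | O=C1[C@H](C)C[C@@H](COC(c2ccccc2)(c2ccccc2)c2ccccc2)O1 | intermediate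
3 | (3R,5S)-3-hydroxy-3-methyl-5-[(trityloxy)methyl]dihydrofuran-2(3H)-one | O=C1[C@](C)(O)C[C@@H](COC(c2ccccc2)(c2ccccc2)c2ccccc2)O1 | intermediate
4 | (2R,4S)-2,4-dihydroxy-N-methoxy-N,2-dimethyl-5-(trityloxy)pentanamide | CON(C)C(=O)[C@](C)(O)C[C@H](O)COC(c1ccccc1)(c1ccccc1)c1ccccc1 | intermediate
5 | (2R,4S)-4-[(tert-butyldimethylsilyl)oxy]-2-hydroxy-N-methoxy-N,2-dimethyl-5-(trityloxy)pentanamide | CON(C)C(=O)[C@](C)(O)C[C@H](O[Si](C)(C)C(C)(C)C)COC(c1ccccc1)(c1ccccc1)c1ccccc1 | intermediate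
6 | but-2-yn-1-ol | CC#CCO | starting material
7 | (2Z)-3-iodobut-2-en-1-ol | OC/C=C(/C)I | intermediate
8 | 1-({[(2Z)-3-iodobut-2-en-1-yl]oxy}methyl)-4-methoxybenzene | COc1ccc(COC/C=C(/C)I)cc1 | intermediate
9 | ethynyltrimethylsilane | C#C[Si](C)(C)C | starting material
10 | {(3Z)-5-[(4-methoxybenzyl)oxy]-3-methylpent-3-en-1-yn-1-yl}trimethylsilane | COc1ccc(COC/C=C(/C)C#C[Si](C)(C)C)cc1 | intermediate
11 | 1-methoxy-4-({[(2Z)-3-methylpent-2-en-4-yn-1-yl]oxy}methyl)benzene | COc1ccc(COC/C=C(/C)C#C)cc1 | intermediate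
12 | (2Z,7R,9S)-9-[(tert-butyldimethylsilyl)oxy]-7-hydroxy-1-[(4-methoxybenzyl)oxy]-3,7-dimethyl-10-(trityloxy)dec-2-en-4-yn-6-one | COc1ccc(COC/C=C(/C)C#CC(=O)[C@](C)(O)C[C@H](O[Si](C)(C)C(C)(C)C)COC(c2ccccc2)(c2ccccc2)c2ccccc2)cc1 | intermediate
13 | (2R)-2-{(2S)-2-[(tert-butyldimethylsilyl)oxy]-3-(trityloxy)propyl}-5-{(2Z)-4-[(4-methoxybenzyl)oxy]but-2-en-2-yl}-2-methylfuran-3(2H)-one | COc1ccc(COC/C=C(/C)C2=CC(=O)[C@@](C)(C[C@H](O[Si](C)(C)C(C)(C)C)COC(c3ccccc3)(c3ccccc3)c3ccccc3)O2)cc1 | intermediate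
14 | (2R)-2-{(2S)-2-[(tert-butyldimethylsilyl)oxy]-3-hydroxypropyl}-5-{(2Z)-4-[(4-methoxybenzyl)oxy]but-2-en-2-yl}-2-methylfuran-3(2H)-one | COc1ccc(COC/C=C(/C)C2=CC(=O)[C@@](C)(C[C@H](O[Si](C)(C)C(C)(C)C)CO)O2)cc1 | intermediate
15 | (2S)-2-[(tert-butyldimethylsilyl)oxy]-3-[(2R)-5-{(2Z)-4-[(4-methoxybenzyl)oxy]but-2-en-2-yl}-2-methyl-3-oxo-2,3-dihydrofuran-2-yl]propanal | COc1ccc(COC/C=C(/C)C2=CC(=O)[C@@](C)(C[C@H](O[Si](C)(C)C(C)(C)C)C=O)O2)cc1 | intermediate
16 | methyl propiolate | C#CC(=O)OC | starting material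
17 | methyl 2-{(1RS,2S)-2-[(tert-butyldimethylsilyl)oxy]-1-hydroxy-3-[(2R)-5-{(2Z)-4-[(4-methoxybenzyl)oxy]but-2-en-2-yl}-2-methyl-3-oxo-2,3-dihydrofuran-2-yl]propyl}prop-2-enoate (C7 epimer mixture) | COc1ccc(COC/C=C(/C)C2=CC(=O)[C@@](C)(C[C@H](O[Si](C)(C)C(C)(C)C)C(O)C(=C)C(=O)OC)O2)cc1 | intermediate
18 | methyl (2Z,4S)-2-(bromomethyl)-4-[(tert-butyldimethylsilyl)oxy]-5-[(2R)-5-{(2Z)-4-[(4-methoxybenzyl)oxy]but-2-en-2-yl}-2-methyl-3-oxo-2,3-dihydrofuran-2-yl]pent-2-enoate | COc1ccc(COC/C=C(/C)C2=CC(=O)[C@@](C)(C[C@H](O[Si](C)(C)C(C)(C)C)/C=C(\CBr)C(=O)OC)O2)cc1 | intermediate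
19 | methyl (2Z,4S)-2-(bromomethyl)-4-[(tert-butyldimethylsilyl)oxy]-5-{(2R)-5-[(2Z)-4-hydroxybut-2-en-2-yl]-2-methyl-3-oxo-2,3-dihydrofuran-2-yl}pent-2-enoate | OC/C=C(/C)C1=CC(=O)[C@@](C)(C[C@H](O[Si](C)(C)C(C)(C)C)/C=C(\CBr)C(=O)OC)O1 | intermediate
20 | methyl (2Z,4S)-2-(bromomethyl)-4-[(tert-butyldimethylsilyl)oxy]-5-{(2R)-2-methyl-3-oxo-5-[(2Z)-4-oxobut-2-en-2-yl]-2,3-dihydrofuran-2-yl}pent-2-enoate | O=C/C=C(/C)C1=CC(=O)[C@@](C)(C[C@H](O[Si](C)(C)C(C)(C)C)/C=C(\CBr)C(=O)OC)O1 | intermediate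
21 | (2Z,4R,8S,9S,11R)-9-[(tert-butyldimethylsilyl)oxy]-2,11-dimethyl-7-methylidene-5,14-dioxatricyclo[9.2.1.0^4,8]tetradeca-1(13),2-diene-6,12-dione | C=C1C(=O)O[C@@H]2/C=C(/C)C3=CC(=O)[C@@](C)(C[C@H](O[Si](C)(C)C(C)(C)C)[C@@H]12)O3 | intermediate
22 | (2Z,4R,8R,9S,11R)-9-hydroxy-2,11-dimethyl-7-methylidene-5,14-dioxatricyclo[9.2.1.0^4,8]tetradeca-1(13),2-diene-6,12-dione | C=C1C(=O)O[C@@H]2/C=C(/C)C3=CC(=O)[C@@](C)(C[C@H](O)[C@@H]12)O3 | intermediate
23 | angelic acid, (2Z)-2-methylbut-2-enoic acid | C/C=C(/C)C(=O)O | starting material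
24 | lychnopholide | C=C1C(=O)O[C@@H]2/C=C(/C)C3=CC(=O)[C@@](C)(C[C@H](OC(=O)/C(C)=C\C)[C@@H]12)O3 | target

**Summary**
- Total steps: 19.
- Longest linear sequence: 15 (steps 1–4 then 9–19; the route from 6 via steps 5–8 is the same length).
- Stereo origin: C8 from 1; C10 in step 2; C6 and C7 in step 17; 4Z from step 5; angelate geometry from 23.

**Three steps most likely to fail, with fallbacks**
1. Step 17 (proposed new Cr-catalysed macro-allylation–lactonisation): ring closure may be slow, or give the cis-lactone or the wrong face. Fallback (known chemistry, different order of ring formation): carry the ynone (before Au cyclisation) through steps 11–16, close the 10-membered ring by stoichiometric, substrate-controlled CrCl2 Barbier allylation–lactonisation, then form the furanone last by transannular Au(I) 5-endo-dig cyclisation.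
2. Step 16 (Z-enal 20 may isomerise to the E-enal, which cannot cyclise). Fallback: move the ring-closing bond to C7–C8 so no enal is needed. Build a 3-(bromomethyl)butenolide on C6 (C6 vinyl carbinol acylated with 2-(bromomethyl)acrylic acid, then ring-closing metathesis) and close it onto a saturated C8 aldehyde with activated Zn. This gives the C8–OH directly for step 19.
3. Step 13 (vinylalane addition to a hindered α-silyloxy aldehyde beside the dienone). Fallback: a masked-acrylate aldol. Add the lithium enolate of methyl 3-(phenylselanyl)propanoate to 15 at −78 °C, then H2O2 selenoxide elimination to reveal the acrylate of 17.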